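Count everything as fractions of the charge, E and X together.

E 0.50 mM; J 0.24 mM (held); X 0.50 mM; time 80 s

    L + X → L.X (k1 = 34 /M/s)
    J ⇌ L, rate k2*(csat - [L]) (k2 = 0.013 /s, csat = 0.24 mM)
    X ⇌ D (K4 = 0.023, k4 = 0.0027 /s)
    E ⇌ D (K4 = 0.023, k4 = 0.0027 /s)
    L + E → L.E (k5 = 59 /M/s)
    2 L → L2 (k6 = 25 /M/s)

- how much L.E there is at 80 s, in percent of the E and X together charged
- concentration of L in solution at 80 s, in percent of saturation

- L is single-handed; E and X are mirror images of each other, charged as a racemate, each of them at the stated concentration
- two of one species on the left: rate k times its square, two consumed each time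
- at the start none of L is dissolved
- run time (flask): 80 s
- the handed part of L does not stay in what it makes, so the products of the two hands are mirror images too

What do you integrate? Free L, as ℓ, its fraction of the charge. E falls pseudo-first-order in ℓ, with rate constant κ = 0.0590 /s per unit fraction, so the part of E remaining is e^(−θ), where θ is κ times the time integral of ℓ.

How does ℓ move? J feeds it, while transfer, E and X together damp it at λ = 0.0595 /s, with E and X held at their charge. So ℓ climbs as ℓ*(one minus e^(−λt)) towards the quasi-steady ℓ* = 5.24%.

And the integral? The exposure, κ times the integral of ℓ up to 80 s, is θ = 0.196.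

Why drop the loss of 2 L? At ℓ* it removes L at 0.00262 /s per L, far slower than λ.

Where is the weak spot? Holding E at its charge: by 80 s my own reckoning leaves 82.2% of it, so my λ runs high late in the run.

So? L.E is half the charge times (one minus e^(−θ)), which gives 8.90%, and saturation comes to 21.7%.

The forecast gives 8.9% and 22.9%, the second above mine, holding that “L rises with a time constant of about 16 s to a quasi-steady value”.

The flask gives 8.94% and 22.9%.

Read back from 8.94%, the exposure of the flask is 0.197, beside my 0.196. The neighbouring flask, the same charge read at 3.0 min, takes the same closed form: θ = 0.505, so L.E should stand at 19.8% of the charge, with 60.4% of the E left. The neighbouring flask reads 21.3% and 58%, and its free L stands at 6.59% of the charge.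

The constants are invented; what happens was integrated by code.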